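## The problem

The target is a 3,3''-biflavanone: two 2-(4-methoxyphenyl)chroman-4-one units joined through C3 and C3'', one with a 5,7-dihydroxy ring A and the other with a 5-hydroxy-7-methoxy ring A. All four stereocentres (2R,3R,2''R,3''R) lie on the chain C2–C3–C3''–C2'', and the central bond joins two carbons that are each α to a ketone. Both rings C are 2,3-cis, the less stable arrangement of a 3-substituted flavanone, so C3 and C3'' must not meet enolising conditions once C4 and C4'' are carbonyl groups; the ketones therefore have to appear late and under neutral conditions. The two halves are homochiral (like), yet no stereocentre of one half can be trusted to steer bond formation in the other, so the absolute sense of each half has to come from a reagent. The halves differ only at O7 against O7'' (OH against OMe), which defeats any plan that builds a symmetric core and then tries to tell two equivalent phenols apart. The fragile elements are the free phenols, the anisyl-benzylic C2–O1 bonds (acid, hydrogenolysis, base-induced opening to a chalcone) and the cis relationships themselves. The feature that opens the molecule is that each ring C (O1, C2, C3, C4, C4a, C8a) is the formal [4+2] adduct of an oxa-diene O1=C8a–C4a=C4, which a salicylaldehyde can supply, and the alkene C2=C3. The chain C2–C3–C3''–C2'' is then a 1,4-bis(4-methoxyphenyl)buta-1,3-diene whose two Z double bonds carry the two cis relationships.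

## Retrosynthesis

**13 to 12.** The three phenolic O–H groups (O5, O7, O5'') are traced back to benzyl ethers in 12. Benzyl ethers survive acid and a quinone oxidant and fall to neutral hydrogenolysis, the one deprotection that neither enolises C3/C3'' nor opens the C2–O1 bonds by elimination. Silyl or acetal groups would not survive the acidic ring-forming step or would need fluoride or acid at the very end. The skeleton is unchanged; the forward step must cleave three aryl benzyl ethers without reducing the aryl ketones or the C2–O1 bonds.

**12 to 11.** The two carbonyl groups are taken back to C4–OMe and C4''–OMe in 11. With C4 tetrahedral, C3 is no longer enolisable, so the cis relationships can be built and handled under acid. A C4 oxygen at the alcohol level is exactly what an aldehyde carbon delivers in a ring-forming step. The neighbouring option, a flavan with C4H2, would need a harder late C–H oxidation. The forward step has to oxidise two benzylic ethers without touching C2–H, the benzyl ethers or C3.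

**11 to 3, 5 and 7.** The bonds O1–C2, C3–C4, O1''–C2'' and C3''–C4'' are cut, which dissolves both rings C and leaves diene 3 and the salicylaldehydes 5 and 7.
- Against a C3–C3'' disconnection (coupling of two flavanone enolates), this cut never makes a bond between enolisable centres and does not default to the trans series.
- Against a C4–C4a/O1–C8a disconnection, it does not pass through a symmetric open-chain core, because 5 and 7 enter one after the other.
- The simplification is large: three achiral fragments replace a compound with six stereocentres.
- The forward reaction must deliver four things. Each oxa-diene must add with oxygen to the anisyl-bearing carbon and carbon to the inner carbon, the orientation of an anethole-type alkene and not that of a diene attacked at its terminus. The addition must be suprafacial, so that Z becomes cis. The same kind of alkene face must be chosen twice. Each aldehyde must meet only one alkene.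
- The design supports these demands as follows. The 4-methoxy groups stabilise positive character at C2 and C2''. In the Z,Z isomer the competing aryl-allyl cation would carry an inward aryl group twisted out of conjugation. A chiral acid supplies face control. The conjugated diene 3 should react faster than the isolated alkene left in mono-adduct 9, so that acetal 8 (from 5) is used up before acetal 10 (from 7) is generated.

**3 to 2 to 1.** The two Z double bonds are taken back to the triple bonds of diyne 2, and the central sp–sp bond of 2 (the future C3–C3'' bond) to an oxidative homocoupling that joins two molecules of alkyne 1. Building the diene by olefination would give E/Z mixtures; syn addition of hydrogen to a diyne fixes both geometries at once. The forward steps are a copper-mediated alkyne dimerisation and a cis-selective semihydrogenation that must stop at the diene.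

**5 and 7 to 4.** The aryl ether bonds are cut back to 2,4,6-trihydroxybenzaldehyde 4. Aldehyde 5 comes from double benzylation, which leaves the chelated ortho hydroxyl free. Aldehyde 7 comes from methylation of the para hydroxyl (6) and then benzylation of one of the two equivalent ortho hydroxyls. Formylating a pre-alkylated phloroglucinol would raise a regiochemical question that alkylating 4 avoids.

## Roads not taken

**Alternative 1:** The four stereocentres are drawn from a cyclobutane, the all-trans head-to-head cinnamic acid photodimer A1. One-electron photocatalytic oxidation would break the bond between the two anisyl-bearing carbons (future C2 and C2''), and each carboxyl group would capture the benzylic carbon of the other half, giving the cis-fused bis-lactone A2 whose ring oxygens are the future O1 and O1''. The rings A would then be attached by arylation.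
- Merits: C3–C3'' and both C2/C3 relationships come from a cheap dimerisation, and there is no regiochemical question. The exo aryl groups of A2 correspond to 2,3-cis and are held by ring fusion. In this respect the road is firmer than the chosen plan, whose cis relationships are kinetic.
- Weak points: diarylcyclobutane radical cations normally revert to alkenes, and a twofold capture by carboxylate with net two-electron oxidation has no close model. A1 is not the photodimer that forms readily and is racemic unless resolved. A2 is C2-symmetric, so two different rings A would have to be placed on two equivalent lactones. Four further bonds (two C4–C4a, two O1–C8a) remain to be made through open-chain intermediates with enolisable C3.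
- Comparison: the chosen plan has to set against the rigidity of A2 that it attaches both rings A while closing rings C and tells them apart simply by the order in which 5 and 7 are added.

**Alternative 2:** The cut is O1–C8a and C4–C4a in both units. Bis-lactone A2 would be opened to the bis(N-methoxy-N-methylamide) diol A3. Its dipotassium alkoxide would add to two equivalents of a 3,5-bis(benzyloxy)-substituted aryne, and each aryl anion would attack the neighbouring amide, closing both rings C at the ketone level to give A4.
- Merits: the carbonyl oxidation state is reached directly, so no counterpart of step 7 is needed. The aryne regiochemistry is favourable (alkoxide meta to the alkoxy group, anion ortho to it), and four bonds form in one operation. In oxidation-state economy this road is better than the chosen one.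
- Weak points: A4 carries four identical benzyl ethers, and the target needs a methyl group on one of two equivalent 7-oxygens, which can only be done statistically. The alkoxides sit next to enolisable carbons in β-hydroxy amide units, so retro-aldol cleavage and drift to the trans series threaten once the lactone rings are open. The supply problem of A2 is inherited.
- Comparison: the chosen plan sets against this road that the unsymmetry of the target costs it nothing.

**Alternative 3:** Only the C2–C3 bond of the dihydroxy unit is cut. Dirhodium tetrakis[N-phthaloyl-(S)-tert-leucinate], Rh2(S-PTTL)4, would decompose diazo ketone A5. The carbenoid at C3 would insert into a benzylic C–H bond of an ortho 4-methoxybenzyl ether, whose CH2 becomes C2 and whose aryl group becomes ring B, giving flavanone A6 with the flavone of the second unit at C3.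
- Merits: enantioselective carbenoid insertion into benzylic ether C–H bonds is closer to established practice than the key step chosen here. The two halves differ from the start, and one ketone is already in place. In precedent for the stereo-determining step this road is ahead.
- Weak points: only one ring C and two stereocentres result. The tetrasubstituted C2''=C3'' bond of the flavone must still be reduced cis and on the right face, beside a C3–H that is α to a ketone and attached to an enone, without loss of benzyl ethers. Insertion to a six-membered ring competes with attack of the carbenoid on the chromone carbonyl oxygen and on the arenes. A5 is a long linear target in itself.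
- Comparison: the chosen plan sets against this road its convergence, with both rings and all four stereocentres made from three simple fragments in one flask.

Key step: step 6

Assumption: the (R)-configured acid is taken to favour the (2R,3S,4S) sense of addition (its antipode is used if the first cycloadduct proves enantiomeric), and C4/C4'' of 9 and 11 are written as the expected 3,4-trans epimers, either epimer converging on 12.

## Route

Step 1
Reactants: 1 4-ethynylanisole (1-ethynyl-4-methoxybenzene), two molecules per molecule of product
Product: 2 1,4-bis(4-methoxyphenyl)buta-1,3-diyne
Conditions: CuCl (10 mol%), TMEDA (20 mol%), O2 (1 atm), acetone, rt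
Reagents that add atoms: 4-ethynylanisole (the second molecule of 1), COc1ccc(C#C)cc1
Why: Glaser–Hay oxidative homocoupling joins two molecules of the terminal arylacetylene through copper acetylides, with O2 as the terminal oxidant; the sp–sp bond made here is the future C3–C3'' bond, and electron-rich arylalkynes are standard substrates.

Step 2
Reactants: 2 1,4-bis(4-methoxyphenyl)buta-1,3-diyne
Product: 3 (1Z,3Z)-1,4-bis(4-methoxyphenyl)buta-1,3-diene
Conditions: H2 (1 atm, stopped after 2 equiv), Pd on CaCO3 poisoned with Pb(OAc)2 (Lindlar catalyst), quinoline, EtOAc, rt, dark
Reagents that add atoms: none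
Why: Lindlar semihydrogenation adds hydrogen syn to each triple bond on the poisoned palladium surface and releases the alkene before further reduction, so both double bonds should be Z; cis,cis-1,4-diarylbutadienes are classically made from the diynes in this way.

Step 3
Reactants: 4 2,4,6-trihydroxybenzaldehyde
Product: 5 4,6-bis(benzyloxy)-2-hydroxybenzaldehyde
Conditions: BnBr (2.05 equiv), K2CO3 (2.1 equiv), DMF, 0 °C to rt
Reagents that add atoms: benzyl bromide (two molecules incorporated), BrCc1ccccc1
Why: Williamson etherification; the para hydroxyl and the non-chelated ortho hydroxyl react, while the remaining ortho hydroxyl is hydrogen-bonded to the formyl group and should stay free, as is usual for acylphloroglucinols.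

Step 4
Reactants: 4 2,4,6-trihydroxybenzaldehyde
Product: 6 2,6-dihydroxy-4-methoxybenzaldehyde
Conditions: Me2SO4 (1.0 equiv), K2CO3 (1.0 equiv), acetone, rt
Reagents that add atoms: dimethyl sulfate, COS(=O)(=O)OC
Why: Williamson O-methylation; the 4-hydroxyl, para to the formyl group and not chelated, is the most acidic oxygen, so one equivalent of a hard methylating agent should take this position in preference to the ortho hydroxyls and to carbon.

Step 5
Reactants: 6 2,6-dihydroxy-4-methoxybenzaldehyde
Product: 7 2-(benzyloxy)-6-hydroxy-4-methoxybenzaldehyde
Conditions: BnBr (1.05 equiv), K2CO3 (1.1 equiv), acetone, reflux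
Reagents that add atoms: benzyl bromide, BrCc1ccccc1
Why: Williamson etherification of one of two equivalent ortho hydroxyls; after the first alkylation the other is locked in a hydrogen bond to the carbonyl group and reacts much more slowly, so the reaction should stop at the monoether.

Step 6
Reactants: 3 (1Z,3Z)-1,4-bis(4-methoxyphenyl)buta-1,3-diene; 5 4,6-bis(benzyloxy)-2-hydroxybenzaldehyde; 7 2-(benzyloxy)-6-hydroxy-4-methoxybenzaldehyde
Product: 11 (2R,3S,4S,2''R,3''S,4''S)-5,7,5''-tris(benzyloxy)-4,4',4'',4''',7''-pentamethoxy-3,3''-biflavan, via dimethyl acetal 8 (not isolated), via mono-cycloadduct 9 (not isolated), via dimethyl acetal 10 (not isolated)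
Conditions: 3 (1.0 equiv), HC(OMe)3 (3 equiv), (R)-3,3'-bis(2,4,6-triisopropylphenyl)-1,1'-binaphthyl-2,2'-diyl hydrogen phosphate (10 mol%), PhMe, −40 °C, dark, slow addition of 5 (1.0 equiv); then 7 (1.3 equiv), HC(OMe)3 (3 equiv), −40 to −20 °C
Reagents that add atoms: trimethyl orthoformate, COC(OC)OC
Why: Proposed new method: acid and orthoformate convert 5 into acetal 8, whose ionisation gives a 1-methoxy ortho-quinone methide held as a hydrogen-bonded ion pair by the chiral phosphate, and this electron-poor oxa-diene (O1, C8a, C4a, C4) adds across one Z alkene of 3 in an inverse-demand, asynchronous [4+2] step in which C4–C3 forms ahead of O1–C2; the closest known reactions are the acid-promoted three-component synthesis of 4-alkoxy-2-arylchromans from salicylaldehydes, orthoformates and styrenes and the chiral-phosphoric-acid-controlled [4+2] additions of ortho-quinone methides to styrenes, neither of which has been run twice on a conjugated Z,Z-diene. Each ring C closes as a six-membered ring in a suprafacial cycloaddition (in the stepwise limit, C–C bond formation followed by 6-endo capture of the anisyl-stabilised cation by the phenolic oxygen inside the ion pair), so the Z geometry becomes the 2,3-cis relationship. The configuration at C2 and C3 is chosen by the phosphate, which binds the phenolic OH and the oxocarbenium unit and leaves one alkene face open; C4 is set by the exo approach and by reversible ionisation of the C4–OMe bond, is written trans to the C3 substituent, and disappears in step 7. The first addition gives 9, in which the diene conjugation is broken and the remaining Z alkene is a less nucleophilic, isolated anethole-type alkene, so 5 should be consumed before 7 is added; 7 then reacts through acetal 10 and closes the second ring C in the same way. The same catalyst should pick the same kind of face again and give the like (2R,2''R) array, which requires catalyst control to dominate over the allylic stereocentre C3. The step needs styrene-type regiochemistry (O1 to the anisyl carbon, C4 to the inner carbon): the 4-methoxy group stabilises cationic character at C2, and in the Z,Z-diene the competing aryl-allyl cation would have to carry an inward aryl group twisted out of conjugation. It also needs the Z alkenes to survive the acid, for which the weak acid, the low temperature and the exclusion of light are chosen.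

Step 7
Reactants: 11 (2R,3S,4S,2''R,3''S,4''S)-5,7,5''-tris(benzyloxy)-4,4',4'',4''',7''-pentamethoxy-3,3''-biflavan
Product: 12 (2R,3R,2''R,3''R)-5,7,5''-tris(benzyloxy)-4',4''',7''-trimethoxy-3,3''-biflavanone
Conditions: DDQ (2.5 equiv), CH2Cl2/pH 7 phosphate buffer (10:1), 0 °C to rt
Reagents that add atoms: water, O
Why: DDQ abstracts hydride from C4–H and C4''–H, which are benzylic to the trioxygenated rings A and α to OMe; water adds to each oxocarbenium ion and the hemiketals lose methanol to give the aryl ketones, the same oxidative cleavage of electron-rich benzylic ethers that removes 4-methoxybenzyl ethers and that functionalises C4 of 5,7-dialkoxyflavans. The C2–H bonds are far less activated, the aryl benzyl ethers are inert, and the buffer should keep C3 and C3'' from epimerising.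

Step 8
Reactants: 12 (2R,3R,2''R,3''R)-5,7,5''-tris(benzyloxy)-4',4''',7''-trimethoxy-3,3''-biflavanone
Product: 13 (2R,3R,2''R,3''R)-5,7,5''-trihydroxy-4',4''',7''-trimethoxy-3,3''-biflavanone
Conditions: H2 (1 atm), 10% Pd/C, EtOAc, rt
Reagents that add atoms: none
Why: Hydrogenolysis of the three aryl benzyl ethers under neutral conditions; flavanone carbonyl groups and C2–O1 bonds normally survive debenzylation at ambient pressure, and the neutral aprotic medium should leave the cis-configured C3 and C3'' untouched.

## Compound list

1 | 4-ethynylanisole (1-ethynyl-4-methoxybenzene) | COc1ccc(C#C)cc1 | starting material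
2 | 1,4-bis(4-methoxyphenyl)buta-1,3-diyne | COc1ccc(cc1)C#CC#Cc1ccc(OC)cc1 | intermediate
3 | (1Z,3Z)-1,4-bis(4-methoxyphenyl)buta-1,3-diene | COc1ccc(cc1)/C=C\C=C/c1ccc(OC)cc1 | intermediate
4 | 2,4,6-trihydroxybenzaldehyde | O=Cc1c(O)cc(O)cc1O | starting material
5 | 4,6-bis(benzyloxy)-2-hydroxybenzaldehyde | O=Cc1c(O)cc(OCc2ccccc2)cc1OCc1ccccc1 | intermediate
6 | 2,6-dihydroxy-4-methoxybenzaldehyde | O=Cc1c(O)cc(OC)cc1O | intermediate
7 | 2-(benzyloxy)-6-hydroxy-4-methoxybenzaldehyde | O=Cc1c(O)cc(OC)cc1OCc1ccccc1 | intermediate
8 | 3,5-bis(benzyloxy)-2-(dimethoxymethyl)phenol, the dimethyl acetal of 5, formed in the flask in step 6 | COC(OC)c1c(O)cc(OCc2ccccc2)cc1OCc1ccccc1 | intermediate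
9 | (2R,3S,4S)-5,7-bis(benzyloxy)-4-methoxy-2-(4-methoxyphenyl)-3-[(Z)-2-(4-methoxyphenyl)ethenyl]chroman (2,3-cis, 3,4-trans), formed in the flask in step 6 | COc1ccc([C@@H]2Oc3cc(OCc4ccccc4)cc(OCc4ccccc4)c3[C@@H](OC)[C@@H]2/C=C\c2ccc(OC)cc2)cc1 | intermediate
10 | 3-(benzyloxy)-2-(dimethoxymethyl)-5-methoxyphenol, the dimethyl acetal of 7, formed in the flask in step 6 | COC(OC)c1c(O)cc(OC)cc1OCc1ccccc1 | intermediate
11 | (2R,3S,4S,2''R,3''S,4''S)-5,7,5''-tris(benzyloxy)-4,4',4'',4''',7''-pentamethoxy-3,3''-biflavan; that is, (2R,3S,4S)-5,7-bis(benzyloxy)-3-[(2R,3S,4S)-5-(benzyloxy)-4,7-dimethoxy-2-(4-methoxyphenyl)chroman-3-yl]-4-methoxy-2-(4-methoxyphenyl)chroman, 2,3-cis and 3,4-trans in both units | COc1ccc([C@@H]2Oc3cc(OCc4ccccc4)cc(OCc4ccccc4)c3[C@@H](OC)[C@@H]2[C@H]2[C@H](OC)c3c(OCc4ccccc4)cc(OC)cc3O[C@H]2c2ccc(OC)cc2)cc1 | intermediate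
12 | (2R,3R,2''R,3''R)-5,7,5''-tris(benzyloxy)-4',4''',7''-trimethoxy-3,3''-biflavanone; that is, (2R,3R)-5,7-bis(benzyloxy)-3-[(2R,3R)-5-(benzyloxy)-7-methoxy-2-(4-methoxyphenyl)-4-oxochroman-3-yl]-2-(4-methoxyphenyl)chroman-4-one, 2,3-cis in both units | COc1ccc([C@@H]2Oc3cc(OCc4ccccc4)cc(OCc4ccccc4)c3C(=O)[C@@H]2[C@H]2C(=O)c3c(OCc4ccccc4)cc(OC)cc3O[C@H]2c2ccc(OC)cc2)cc1 | intermediate
13 | (2R,3R,2''R,3''R)-5,7,5''-trihydroxy-4',4''',7''-trimethoxy-3,3''-biflavanone; that is, (2R,3R)-5,7-dihydroxy-3-[(2R,3R)-5-hydroxy-7-methoxy-2-(4-methoxyphenyl)-4-oxochroman-3-yl]-2-(4-methoxyphenyl)chroman-4-one, 2,3-cis in both units | COc1ccc([C@@H]2Oc3cc(O)cc(O)c3C(=O)[C@@H]2[C@H]2C(=O)c3c(O)cc(OC)cc3O[C@H]2c2ccc(OC)cc2)cc1 | target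

## Step count and least certain steps

Total step count: 8. Longest linear sequence: 5 steps (4 to 6 to 7 to 11 to 12 to 13; the diene branch 1 to 2 to 3 to 11 to 12 to 13 is equally long).

**Step 6 (key step).** Three processes are the most likely to fail.
- The first oxa-diene may add with diene-type orientation, its carbon bonding to the anisyl-bearing terminus, because a conjugated diene normally takes an electrophile at its end.
- The ion pair may collapse more slowly than the C2–C3 bond rotates, or the diene may isomerise under acid, so that cis is lost.
- The second addition may be mismatched, because the stereocentre C3 beside the remaining Z alkene exerts its own allylic-strain bias.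

Self-condensation of the electron-rich aldehydes is a further drain, which slow addition is meant to limit. If only the rate is at fault, the N-triflyl phosphoramide of the same binaphthyl backbone is the first variable.

Fallback with known chemistry, setting out from 2 (with 5 and 7) and returning at 11: the rings are closed one at a time on alkenes of unambiguous polarity, and control by the chiral acid is given up.
- Monohydroboration of 2 with disiamylborane and protonolysis with acetic acid gives (Z)-1,4-bis(4-methoxyphenyl)but-1-en-3-yne F1. Here the second alkene is masked as an alkyne, a much poorer cation-stabilising group than a styryl group.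
- The established three-component reaction of 5, trimethyl orthoformate and F1 under an achiral acid (diphenyl hydrogen phosphate, CH2Cl2, low temperature) gives racemic (2R,3S,4S)-5,7-bis(benzyloxy)-4-methoxy-2-(4-methoxyphenyl)-3-[(4-methoxyphenyl)ethynyl]chroman F2.
- Semihydrogenation of F2 over Pd/CaCO3 poisoned with Pb(OAc)2 gives 9 as an isolated racemate.
- The same three-component reaction with 7 gives racemic 11 beside its unlike diastereomer, which is removed by chromatography.
- The enantiomers of 11 are separated on a chiral stationary phase, and the route continues with step 7.

**Step 7.** Hydride abstraction may also occur at the anisyl-benzylic C2–H. The C4 oxocarbenium ion may lose the C3 proton, or the acidic hydroquinone may epimerise C3 of the ketone; both would erase the cis relationship. Fallback from 11, returning at 12: the oxygen is unmasked first and oxidised as an alcohol. Solvolysis of both methyl ethers in aqueous acetone with catalytic pyridinium p-toluenesulfonate gives (2R,3S,2''R,3''S)-5,7,5''-tris(benzyloxy)-4',4''',7''-trimethoxy-3,3''-biflavan-4,4''-diol F3 (C4 epimers). Dess–Martin periodinane buffered with NaHCO3 then oxidises F3 to 12.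

**Step 2.** Over-reduction and Z-to-E isomerisation on the catalyst surface would give diene isomers and alkenes that are hard to separate from 3. Fallback from 1, returning at 3: each double bond is fixed before the central bond is made.
- Iodination of 1 (N-iodosuccinimide, catalytic AgNO3, acetone) gives 1-(iodoethynyl)-4-methoxybenzene F4.
- Hydroboration with dicyclohexylborane and protonolysis with acetic acid gives (Z)-1-(2-iodoethenyl)-4-methoxybenzene F5.
- Reductive homocoupling of two molecules of F5 with bis(1,5-cyclooctadiene)nickel (zerovalent nickel) in DMF, which joins alkenyl halides with retention of geometry, gives 3.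

**Step 8.** Epimerisation at C3/C3'' on the catalyst, or reductive opening of the anisyl-benzylic C2–O1 bonds, would spoil the last step. Fallback from 12, returning at 13: non-reductive dealkylation with BCl3 and pentamethylbenzene in CH2Cl2 at −78 °C, the benzyl cations being trapped by the arene. No new compound is made.

**Step 4.** Over-methylation, methylation of an ortho hydroxyl or C-methylation of the phloroglucinol ring would lower the supply of 6. Fallback from 4, returning at 6: exhaustive methylation (Me2SO4, K2CO3, acetone, reflux) gives 2,4,6-trimethoxybenzaldehyde F6. Chelation-controlled cleavage of the two methyl ethers ortho to the formyl group with AlCl3 in CH2Cl2 then gives 6 with the para methyl ether intact.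

## Further compounds

F1 | step 6 | (Z)-1,4-bis(4-methoxyphenyl)but-1-en-3-yne | COc1ccc(cc1)/C=C\C#Cc1ccc(OC)cc1
F2 | step 6 | racemic (2R,3S,4S)-5,7-bis(benzyloxy)-4-methoxy-2-(4-methoxyphenyl)-3-[(4-methoxyphenyl)ethynyl]chroman (one enantiomer drawn) | COc1ccc([C@@H]2Oc3cc(OCc4ccccc4)cc(OCc4ccccc4)c3[C@@H](OC)[C@@H]2C#Cc2ccc(OC)cc2)cc1
F3 | step 7 | (2R,3S,2''R,3''S)-5,7,5''-tris(benzyloxy)-4',4''',7''-trimethoxy-3,3''-biflavan-4,4''-diol (C4 and C4'' epimers) | COc1ccc([C@@H]2Oc3cc(OCc4ccccc4)cc(OCc4ccccc4)c3C(O)[C@@H]2[C@H]2C(O)c3c(OCc4ccccc4)cc(OC)cc3O[C@H]2c2ccc(OC)cc2)cc1
F4 | step 2 | 1-(iodoethynyl)-4-methoxybenzene | COc1ccc(cc1)C#CI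
F5 | step 2 | (Z)-1-(2-iodoethenyl)-4-methoxybenzene | COc1ccc(cc1)/C=C\I
F0 | step 8 | none | none
F6 | step 4 | 2,4,6-trimethoxybenzaldehyde | COc1cc(OC)c(C=O)c(OC)c1
A1 | alternative 1 | all-trans 3,4-bis(4-methoxyphenyl)cyclobutane-1,2-dicarboxylic acid (δ-truxinic type) | OC(=O)[C@@H]1[C@@H](C(=O)O)[C@H](c2ccc(OC)cc2)[C@H]1c1ccc(OC)cc1
A2 | alternative 1 | exo,exo-2,6-bis(4-methoxyphenyl)-3,7-dioxabicyclo[3.3.0]octane-4,8-dione | O=C1O[C@@H](c3ccc(OC)cc3)[C@H]2[C@@H]1[C@H](c1ccc(OC)cc1)OC2=O
A3 | alternative 2 | 2,3-bis[hydroxy(4-methoxyphenyl)methyl]-N,N'-dimethoxy-N,N'-dimethylbutanediamide, configured as in A2 | COc1ccc([C@H](O)[C@H](C(=O)N(C)OC)[C@@H](C(=O)N(C)OC)[C@@H](O)c2ccc(OC)cc2)cc1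
A4 | alternative 2 | (2R,3R,2''R,3''R)-5,7,5'',7''-tetrakis(benzyloxy)-4',4'''-dimethoxy-3,3''-biflavanone | COc1ccc([C@@H]2Oc3cc(OCc4ccccc4)cc(OCc4ccccc4)c3C(=O)[C@@H]2[C@H]2C(=O)c3c(OCc4ccccc4)cc(OCc4ccccc4)cc3O[C@H]2c2ccc(OC)cc2)cc1
A5 | alternative 3 | 1-{4-(benzyloxy)-2,6-bis[(4-methoxybenzyl)oxy]phenyl}-2-[5-(benzyloxy)-7-methoxy-2-(4-methoxyphenyl)-4-oxo-4H-chromen-3-yl]-2-diazoethan-1-one | COc1ccc(COc2cc(OCc3ccccc3)cc(OCc3ccc(OC)cc3)c2C(=O)C(=[N+]=[N-])C2=C(c3ccc(OC)cc3)Oc3cc(OC)cc(OCc4ccccc4)c3C2=O)cc1
A6 | alternative 3 | (2R,3R)-7-(benzyloxy)-3-[5-(benzyloxy)-7-methoxy-2-(4-methoxyphenyl)-4-oxo-4H-chromen-3-yl]-5-[(4-methoxybenzyl)oxy]-2-(4-methoxyphenyl)chroman-4-one | COc1ccc([C@@H]2Oc3cc(OCc4ccccc4)cc(OCc4ccc(OC)cc4)c3C(=O)[C@@H]2C2=C(c3ccc(OC)cc3)Oc3cc(OC)cc(OCc4ccccc4)c3C2=O)cc1
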